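I start from a balance: each incoming ligand charged sits on a complex, is still free, or has gone elsewhere, and a complex with two exchanged holds two. Violet, red and amber are on the bench, and they differ in ligand charge.

common to all: starting complex 11 mM

|  | incoming ligand | scavenger | remark | time |
|---|---|---|---|---|
| noon | 8 mM | 8.8 mM | run made earlier |  |
| summer | 32 mM | 8.8 mM | run made earlier |  |
| violet | 5.50 mM | 8.80 mM |  | 6.0 min |
| red | 16.5 mM | 8.80 mM |  | 6.0 min |
| amber | 22.0 mM | 8.80 mM |  | 6.0 min |

| run | time / min | complex with one exchanged / % |
|---|---|---|
| noon | 0.417 | 14.5 |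
| noon | 1.00 | 24.1 |
| noon | 2.00 | 29.1 |
| noon | 3.00 | 28.9 |
| noon | 4.00 | 30.4 |
| summer | 0.333 | 33.7 |
| summer | 0.667 | 37.5 |
| summer | 1.33 | 32.5 |
| summer | 2.00 | 27.4 |
| summer | 4.00 | 18.7 |

(scatter of a reading: 1 percentage point)

- final complex with one exchanged, as a percentage of the starting complex charged, for each flask in turn (violet, red, amber)



Noon stalls: its last readings of complex with one exchanged average B = 29.5% of the charge. I read summer's rise and fall as two steps of similar speed, so at exchange depth x, B = x·e^−x and uptake = 2(1 − e^−x) − B. Going round x = B·e^x from 0.5 gives 0.486, then 0.479. I therefore reckon noon's uptake at 0.464 of the complex charge, and dividing by its ligand charge gives the capture share, ligand on complexes per ligand charged: 0.639.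

If that share holds, uptakes are 0.319, 0.958 and 1.28 for violet, red and amber. Two rounds of x = ln((2 + x)/(2 − uptake)) give x = 0.323, 1.07 and 1.58, so I expect 23.4%, 36.7% and 32.5%. Don't shift the sampling of red and amber from 6.0 min: summer's reading went from 37.5% at 0.667 min to 18.7% at 4.00 min.

The forecast gives 23.5%, 36% and 31%, on the ground “the scavenger must be removing free ligand”.

The flasks give 24.1%, 31.7% and 21.4%.

    starting complex + incoming ligand ⇌ leaving ligand + complex with one exchanged (K = 0.600, k = 1.10 L mol⁻¹ s⁻¹)
    complex with one exchanged + incoming ligand ⇌ leaving ligand + complex with two exchanged (K = 4.80, k = 0.970 L mol⁻¹ s⁻¹)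
    incoming ligand → decomposed reagent (k = 0.00660 s⁻¹)
    leaving ligand + incoming ligand ⇌ idle adduct, settled at all times (K = 140 L mol⁻¹)
    scavenger + leaving ligand → scavenged by-product (k = 81.0 L mol⁻¹ s⁻¹)

Violet holds 3.91% complex with two exchanged at 6.00 min, so its capture share comes to 0.638, beside the 0.639 carried from noon. In red that share asks for an uptake of 0.958, but red's uptake is lower, 0.853 equiv. Red's scavenger, its limiting reagent, stands at 0% of its charge at 6.00 min, and red's starting complex stands at 41.5%, up from 39.5% at 3.00 min.

(All runs were generated by integration from invented constants.)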